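## Retrosynthetic overview

1. Target ⇒ the 1,10-oxirane is closed last (C10–O⁻ displaces a C1 mesylate with inversion); the C3 angelate and C4–OH come from anti-opening of a 3,4-epoxide on a (3Z)-cyclodecene; the four esters come from orthogonally masked alcohols (TBS, PMB, PMP).
2. Ten-membered ring ⇒ anionic oxy-Cope ring expansion of a cis-1,2-dialkenylcyclohexanol (breaks C4–C9, makes C1–C2) with enolate hydroxylation in the same flask (sets C1 and C10). This replaces the usual RCM or NHK macrocyclisation.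
3. Dialkenylcyclohexanol ⇒ cyclohexanone + (E)-2-lithio enol ether; the quaternary carbon (Me, vinyl) and the C5–OH ⇒ vinyl-migrating semipinacol rearrangement of an epoxy carbinol.
4. Epoxy carbinol ⇒ (S)-carvone (C7) by α'-hydroxylation and Mitsunobu inversion (C8), 1,2-vinylation and hydroxyl-directed epoxidation (C5).
5. Ring order: cyclohexane (chiral pool) → cyclodecane (oxy-Cope) → oxirane (last step).

Assumption: the given SMILES defines the target; germacrane numbering is used (1R,3S,4S,5R,7R,8S,9S,10R, Z-angelate), and carvone C1/C2/C3/C4/C5/C6 become C9/C4/C5/C6/C7/C8. PMB = 4-methoxybenzyl, PMP = 4-methoxyphenyl, TBS = tert-butyldimethylsilyl.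

## Route

Step 1
Reactants: 1 (S)-(+)-carvone
Product: 3 (5R,6R)-6-hydroxycarvone (OH trans to isopropenyl), via lithium dienolate 2 (not isolated)
Conditions: LDA, THF, -78 °C; then 2-(phenylsulfonyl)-3-phenyloxaziridine, -78 °C; H2O
Reagents that add atoms: 2-(phenylsulfonyl)-3-phenyloxaziridine, O=S(=O)(c1ccccc1)N1OC1c1ccccc1
Why: Kinetic α'-deprotonation and Davis enolate hydroxylation occur at C6 anti to the neighbouring isopropenyl group, giving the trans ketol whose carbinol centre (future C8) is inverted in step 2.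

Step 2
Reactants: 3 (5R,6R)-6-hydroxycarvone
Product: 4 (5R,6S)-6-(4-methoxyphenoxy)carvone (ArO cis to isopropenyl)
Conditions: 4-methoxyphenol, PPh3, DIAD, toluene, 0 °C to rt
Reagents that add atoms: 4-methoxyphenol, COc1ccc(O)cc1
Why: Mitsunobu etherification is an SN2 inversion at the activated α-keto carbon, which places the oxygen cis to isopropenyl and so sets C8 as a CAN-cleavable PMP ether.

Step 3
Reactants: 4 (5R,6S)-6-(4-methoxyphenoxy)carvone
Product: 5 (1R,5R,6S)-6-(4-methoxyphenoxy)-2-methyl-5-(prop-1-en-2-yl)-1-vinylcyclohex-2-en-1-ol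
Conditions: vinylMgBr, THF, -78 °C
Reagents that add atoms: vinylmagnesium bromide, C=C[Mg]Br
Why: Grignard 1,2-addition to the enone takes the axial trajectory anti to the pseudoaxial C6 aryloxy group (Felkin-type), so the new OH is cis to ArO and isopropenyl.

Step 4
Reactants: 5 vinyl carbinol
Product: 6 2,3-epoxide of 5 on the hydroxyl face
Conditions: VO(acac)2 (cat.), t-BuOOH, CH2Cl2, 0 °C
Reagents that add atoms: tert-butyl hydroperoxide, CC(C)(C)OO
Why: Vanadium-catalysed hydroxyl-directed epoxidation delivers oxygen only to the electron-rich ring alkene on the face of the tertiary OH, which fixes the configuration of the future C5 oxygen.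

Step 5
Reactants: 6 syn-epoxy carbinol
Product: 7 3-hydroxy-6-(4-methoxyphenoxy)-2-methyl-5-(prop-1-en-2-yl)-2-vinylcyclohexan-1-one
Conditions: BF3·OEt2 (0.3 equiv), CH2Cl2, -78 °C
Reagents that add atoms: none
Why: In this semipinacol rearrangement of a 2,3-epoxy alcohol the vinyl group, anti-periplanar to the breaking tertiary C–O bond, migrates with inversion, giving the ketone (C9), the quaternary carbon (vinyl trans, methyl cis to the new C5–OH) and the C5 carbinol.

Step 6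
Reactants: 7 β-hydroxy ketone
Product: 8 3-O-TBS ether of 7
Conditions: TBSOTf, 2,6-lutidine, CH2Cl2, -78 °C
Reagents that add atoms: tert-butyldimethylsilyl triflate, CC(C)(C)[Si](C)(C)OS(=O)(=O)C(F)(F)F
Why: Silyl protection of the hindered secondary alcohol blocks retro-aldol cleavage and survives the organolithium and potassium bases that follow.

Step 7
Reactants: 9 4-methoxybenzyl alcohol
Product: 12 4-methoxybenzyl prop-1-yn-1-yl ether, via dichlorovinyl ether 10 (not isolated), via lithium alkoxyacetylide 11 (not isolated)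
Conditions: KH, THF; Cl2C=CHCl, rt; n-BuLi, -78 to -40 °C; MeI, HMPA, -78 °C to rt
Reagents that add atoms: trichloroethylene, ClC=C(Cl)Cl; iodomethane, CI
Why: Greene-type one-pot ynol ether synthesis: alkoxide addition to dichloroacetylene formed from trichloroethylene, dehydrochlorination and Cl–Li exchange to the lithium acetylide, then C-methylation.

Step 8
Reactants: 12 4-methoxybenzyl prop-1-yn-1-yl ether
Product: 14 (E)-2-iodo-1-(4-methoxybenzyloxy)prop-1-ene, via alkenylzirconocene 13 (not isolated)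
Conditions: Cp2Zr(H)Cl, THF, 0 °C to rt; then I2, 0 °C
Reagents that add atoms: iodine, II
Why: Schwartz hydrozirconation adds H–Zr syn with zirconium on the carbon β to oxygen, and iodinolysis with retention gives the iodide with iodine trans to the alkoxy group.

Step 9
Reactants: 14 (E)-2-iodo-1-(4-methoxybenzyloxy)prop-1-ene; 8 silyl ether ketone
Product: 16 cis-1,2-dialkenylcyclohexanol (1-OH cis to 6-OAr; alkenyl cis to vinyl), via alkenyllithium 15 (not isolated)
Conditions: 14, t-BuLi (2 equiv), Et2O, -78 °C; then 8, THF, -78 °C; H2O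
Reagents that add atoms: none
Why: Iodine–lithium exchange with retention is followed by 1,2-addition along the axial trajectory anti to the axial C8 aryloxy and axial methyl groups, so the alkenyl group is axial and cis to the equatorial vinyl group.

Step 10
Reactants: 16 cis-1,2-dialkenylcyclohexanol
Product: 19 (3Z)-10-hydroxy-1-(PMB-oxy)-8-(PMP-oxy)-5-(TBS-oxy)germacra-3,11-dien-9-one, via potassium alkoxide 17 (not isolated), via potassium enolate 18 (not isolated)
Conditions: KHMDS, 18-crown-6, THF, 0 °C to rt; then 2-(phenylsulfonyl)-3-phenyloxaziridine, -78 °C; H2O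
Reagents that add atoms: 2-(phenylsulfonyl)-3-phenyloxaziridine, O=S(=O)(c1ccccc1)N1OC1c1ccccc1
Why: The anionic oxy-Cope [3,3] rearrangement through the chair available to the axial-alkenyl/equatorial-vinyl isomer gives the 3Z alkene and sets C1 (OPMB equatorial from the E enol ether), and Davis hydroxylation of the ring-E enolate on its peripheral face sets C10.

Step 11
Reactants: 19 α-hydroxy ketone
Product: 20 (3Z)-1-(PMB-oxy)-8-(PMP-oxy)-5-(TBS-oxy)germacra-3,11-diene-9,10-diol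
Conditions: Zn(BH4)2, Et2O, -20 °C
Reagents that add atoms: none
Why: Chelation-controlled reduction (zinc bridges C10–O and C9=O, hydride enters from the methyl side, which is also the peripheral face) gives the erythro diol and sets C9.

Step 12
Reactants: 20 9,10-diol
Product: 21 3,4-epoxide of 20 (epoxide O trans to 5-OTBS)
Conditions: mCPBA, NaHCO3, CH2Cl2, 0 °C
Reagents that add atoms: 3-chloroperbenzoic acid, OOC(=O)c1cccc(Cl)c1
Why: Prilezhaev epoxidation picks the trisubstituted Z alkene over the isopropenyl group and attacks the peripheral face trans to the allylic silyloxy group, as in medium-ring (Z)-cycloalkenyl derivatives, which sets C4.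

Step 13
Reactants: 21 epoxy silyl ether
Product: 22 3,4-epoxy-5-ol
Conditions: TBAF, AcOH, THF, rt
Reagents that add atoms: none
Why: Buffered fluoride desilylation frees the C5 hydroxyl without Payne rearrangement of the neighbouring epoxide.

Step 14
Reactants: 22 3,4-epoxy-5-ol
Product: 23 3-angelate 4,5,9,10-tetraol
Conditions: angelic acid, Ti(OiPr)4, CH2Cl2, rt
Reagents that add atoms: angelic acid, C/C=C(/C)C(=O)O
Why: Titanium-mediated opening of a 2,3-epoxy alcohol by a carboxylic acid at C3 (Sharpless-type) is an SN2 inversion that sets C3 and installs the angelate directly, while C4 keeps the epoxide oxygen.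

Step 15
Reactants: 23 3-angelate tetraol
Product: 24 5,9-diacetate
Conditions: Ac2O, pyridine, DMAP (cat.), CH2Cl2, 0 °C to rt
Reagents that add atoms: acetic anhydride, CC(=O)OC(C)=O
Why: DMAP-catalysed acetylation esterifies the two free secondary alcohols (C5, C9), while the tertiary C4 and C10 hydroxyls are too hindered to react.

Step 16
Reactants: 24 5,9-diacetate
Product: 25 1-alcohol (PMB removed)
Conditions: DDQ, CH2Cl2/pH 7 buffer, 0 °C
Reagents that add atoms: none
Why: Oxidative PMB ether cleavage by DDQ leaves the PMP aryl ether, the esters and the alkenes untouched.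

Step 17
Reactants: 25 1-alcohol
Product: 26 1-mesylate
Conditions: MsCl, Et3N, CH2Cl2, -20 °C
Reagents that add atoms: methanesulfonyl chloride, CS(=O)(=O)Cl
Why: Sulfonylation of the only secondary alcohol turns C1–O into the leaving group for the final epoxide closure.

Step 18
Reactants: 26 1-mesylate
Product: 27 8-alcohol (PMP removed)
Conditions: CAN, MeCN/H2O, 0 °C
Reagents that add atoms: none
Why: Ceric ammonium nitrate oxidatively dearylates the PMP ether to the C8 alcohol at a stage where no acid-sensitive epoxide is present.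

Step 19
Reactants: 27 8-alcohol
Product: 28 8-senecioate 1-mesylate
Conditions: 3-methylbut-2-enoyl chloride, pyridine, DMAP (cat.), CH2Cl2, 0 °C
Reagents that add atoms: 3-methylbut-2-enoyl chloride, CC(C)=CC(=O)Cl
Why: Acylation of the single remaining secondary hydroxyl with the acid chloride uses a weak base to avoid deconjugation of the senecioyl group.

Step 20
Reactants: 28 8-senecioate 1-mesylate
Product: 29 target CNP0416509.1
Conditions: DBU, toluene, rt
Reagents that add atoms: none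
Why: Intramolecular Williamson-type SN2 displacement of the C1 mesylate by the C10 alkoxide closes the oxirane with inversion at C1, giving the cis-1,10-epoxide.

## Compound list

1 | (S)-(+)-carvone = (5S)-2-methyl-5-(prop-1-en-2-yl)cyclohex-2-en-1-one | C=C(C)[C@H]1CC=C(C)C(=O)C1 | starting material
2 | lithium dienolate of 1 (O-Li on C1; C1=C6 and C2=C3) | C=C(C)[C@H]1CC=C(C)C(O[Li])=C1 | intermediate
3 | (5R,6R)-6-hydroxy-2-methyl-5-(prop-1-en-2-yl)cyclohex-2-en-1-one (OH trans to isopropenyl) | C=C(C)[C@H]1CC=C(C)C(=O)[C@@H]1O | intermediate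
4 | (5R,6S)-6-(4-methoxyphenoxy)-2-methyl-5-(prop-1-en-2-yl)cyclohex-2-en-1-one (ArO cis to isopropenyl) | C=C(C)[C@H]1CC=C(C)C(=O)[C@H]1Oc2ccc(OC)cc2 | intermediate
5 | (1R,5R,6S)-6-(4-methoxyphenoxy)-2-methyl-5-(prop-1-en-2-yl)-1-vinylcyclohex-2-en-1-ol (OH cis to ArO) | C=C(C)[C@H]1CC=C(C)[C@](O)(C=C)[C@H]1Oc2ccc(OC)cc2 | intermediate
6 | 2,3-epoxide of 5 on the hydroxyl face (OH / epoxide O / ArO / isopropenyl all cis) | C=C(C)[C@H]1C[C@H]2O[C@@]2(C)[C@](O)(C=C)[C@H]1Oc3ccc(OC)cc3 | intermediate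
7 | 3-hydroxy-6-(4-methoxyphenoxy)-2-methyl-5-(prop-1-en-2-yl)-2-vinylcyclohexan-1-one (2-Me / 3-OH / 5-isopropenyl / 6-OAr cis; 2-vinyl trans) | C=C(C)[C@H]1C[C@@H](O)[C@](C)(C=C)C(=O)[C@H]1Oc2ccc(OC)cc2 | intermediate
8 | 3-O-tert-butyldimethylsilyl ether of 7 | C=C(C)[C@H]1C[C@@H](O[Si](C)(C)C(C)(C)C)[C@](C)(C=C)C(=O)[C@H]1Oc2ccc(OC)cc2 | intermediate
9 | 4-methoxybenzyl alcohol | COc1ccc(CO)cc1 | starting material
10 | (E)-1,2-dichlorovinyl 4-methoxybenzyl ether | Cl/C=C(Cl)\OCc1ccc(OC)cc1 | intermediate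
11 | lithium 2-(4-methoxybenzyloxy)acetylide | [Li]C#COCc1ccc(OC)cc1 | intermediate
12 | 4-methoxybenzyl prop-1-yn-1-yl ether | CC#COCc1ccc(OC)cc1 | intermediate
13 | chloro[(E)-1-(4-methoxybenzyloxy)prop-1-en-2-yl]zirconocene (Cp drawn sigma-bonded; Zr trans to O) | C/C(=C\OCc1ccc(OC)cc1)[Zr](Cl)(C1C=CC=C1)C1C=CC=C1 | intermediate
14 | (E)-2-iodo-1-(4-methoxybenzyloxy)prop-1-ene (I trans to O) | I/C(C)=C/OCc1ccc(OC)cc1 | intermediate
15 | (Z)-1-(4-methoxybenzyloxy)prop-1-en-2-yllithium (Li trans to O) | [Li]/C(C)=C/OCc1ccc(OC)cc1 | intermediate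
16 | 3-(TBS-oxy)-6-(4-methoxyphenoxy)-2-methyl-1-[(E)-1-(PMB-oxy)prop-1-en-2-yl]-5-(prop-1-en-2-yl)-2-vinylcyclohexan-1-ol (1-OH cis to 6-OAr; alkenyl cis to vinyl) | C=C(C)[C@H]1C[C@@H](O[Si](C)(C)C(C)(C)C)[C@](C)(C=C)[C@](O)(/C(C)=C/OCc2ccc(OC)cc2)[C@H]1Oc3ccc(OC)cc3 | intermediate
17 | potassium alkoxide of 16 | C=C(C)[C@H]1C[C@@H](O[Si](C)(C)C(C)(C)C)[C@](C)(C=C)[C@](O[K])(/C(C)=C/OCc2ccc(OC)cc2)[C@H]1Oc3ccc(OC)cc3 | intermediate
18 | ring-expanded potassium enolate: (3Z)-1-(PMB-oxy)-8-(PMP-oxy)-5-(TBS-oxy)germacra-3,9,11-trien-9-olate (C8 and C1 trans across C9=C10) | C=C(C)[C@H]1C[C@@H](O[Si](C)(C)C(C)(C)C)/C(C)=C\C[C@H](OCc2ccc(OC)cc2)/C(C)=C(\O[K])[C@H]1Oc3ccc(OC)cc3 | intermediate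
19 | (1S,3Z,5R,7R,8S,10R)-10-hydroxy-1-(PMB-oxy)-8-(PMP-oxy)-5-(TBS-oxy)germacra-3,11-dien-9-one | C=C(C)[C@H]1C[C@@H](O[Si](C)(C)C(C)(C)C)/C(C)=C\C[C@H](OCc2ccc(OC)cc2)[C@@](C)(O)C(=O)[C@H]1Oc3ccc(OC)cc3 | intermediate
20 | (3Z)-1-(PMB-oxy)-8-(PMP-oxy)-5-(TBS-oxy)germacra-3,11-diene-9,10-diol (C9 as in target; 9-OH and 10-OH erythro) | C=C(C)[C@H]1C[C@@H](O[Si](C)(C)C(C)(C)C)/C(C)=C\C[C@H](OCc2ccc(OC)cc2)[C@@](C)(O)[C@@H](O)[C@H]1Oc3ccc(OC)cc3 | intermediate
21 | 3,4-epoxide of 20 (cis-epoxide; O trans to 5-OTBS) | C=C(C)[C@H]1C[C@@H](O[Si](C)(C)C(C)(C)C)[C@]2(C)O[C@@H]2C[C@H](OCc3ccc(OC)cc3)[C@@](C)(O)[C@@H](O)[C@H]1Oc4ccc(OC)cc4 | intermediate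
22 | 3,4-epoxy-1-(PMB-oxy)-8-(PMP-oxy)germacr-11-ene-5,9,10-triol | C=C(C)[C@H]1C[C@@H](O)[C@]2(C)O[C@@H]2C[C@H](OCc3ccc(OC)cc3)[C@@](C)(O)[C@@H](O)[C@H]1Oc4ccc(OC)cc4 | intermediate
23 | 3-angeloyloxy-1-(PMB-oxy)-8-(PMP-oxy)germacr-11-ene-4,5,9,10-tetraol (C3 / C4 / C5 as in target) | C=C(C)[C@H]1C[C@@H](O)[C@](C)(O)[C@@H](OC(=O)/C(C)=C\C)C[C@H](OCc3ccc(OC)cc3)[C@@](C)(O)[C@@H](O)[C@H]1Oc4ccc(OC)cc4 | intermediate
24 | 5,9-diacetate of 23 | C=C(C)[C@H]1C[C@@H](OC(C)=O)[C@](C)(O)[C@@H](OC(=O)/C(C)=C\C)C[C@H](OCc3ccc(OC)cc3)[C@@](C)(O)[C@@H](OC(C)=O)[C@H]1Oc4ccc(OC)cc4 | intermediate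
25 | 5,9-diacetoxy-3-angeloyloxy-8-(PMP-oxy)germacr-11-ene-1,4,10-triol (C1 opposite to target) | C=C(C)[C@H]1C[C@@H](OC(C)=O)[C@](C)(O)[C@@H](OC(=O)/C(C)=C\C)C[C@H](O)[C@@](C)(O)[C@@H](OC(C)=O)[C@H]1Oc2ccc(OC)cc2 | intermediate
26 | 1-O-methanesulfonate of 25 | C=C(C)[C@H]1C[C@@H](OC(C)=O)[C@](C)(O)[C@@H](OC(=O)/C(C)=C\C)C[C@H](OS(C)(=O)=O)[C@@](C)(O)[C@@H](OC(C)=O)[C@H]1Oc2ccc(OC)cc2 | intermediate
27 | 5,9-diacetoxy-3-angeloyloxy-1-mesyloxygermacr-11-ene-4,8,10-triol | C=C(C)[C@H]1C[C@@H](OC(C)=O)[C@](C)(O)[C@@H](OC(=O)/C(C)=C\C)C[C@H](OS(C)(=O)=O)[C@@](C)(O)[C@@H](OC(C)=O)[C@H]1O | intermediate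
28 | 8-O-senecioate of 27 | C=C(C)[C@H]1C[C@@H](OC(C)=O)[C@](C)(O)[C@@H](OC(=O)/C(C)=C\C)C[C@H](OS(C)(=O)=O)[C@@](C)(O)[C@@H](OC(C)=O)[C@H]1OC(=O)C=C(C)C | intermediate
29 | CNP0416509.1 = (1R,3S,4S,5R,7R,8S,9S,10R)-5,9-diacetoxy-3-angeloyloxy-1,10-epoxy-4-hydroxy-8-senecioyloxygermacr-11-ene | C=C(C)[C@H]1C[C@@H](OC(C)=O)[C@](C)(O)[C@@H](OC(=O)/C(C)=C\C)C[C@H]2O[C@@]2(C)[C@@H](OC(C)=O)[C@H]1OC(=O)C=C(C)C | target

## Step count and risks

Total step count: 20. Longest linear sequence: 18 steps (steps 1–6 and 9–20 from 1); steps 7–8 make fragment 14.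

The three steps most likely to fail:

Step 10 (oxy-Cope and enolate hydroxylation). The free β-alkoxy enolate 18 can lose PMBO⁻ by E1cB elimination, and the rearrangement relies on one chair conformer. The fallback sets out from 16 and comes back at 19 by a neutral silyloxy-Cope/Rubottom sequence. 16 is silylated (TMS-imidazole) to the trimethylsilyl ether F4. Heating F4 (o-dichlorobenzene, about 180 °C) takes it through the same chair to the ring-expanded trimethylsilyl enol ether F5, which cannot eliminate. F5 is oxidised on its peripheral face with dimethyldioxirane at -78 °C, and mild acid (citric acid, MeOH) removes the silyl group to give 19.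

Step 14 (carboxylate opening of the epoxide at C3). This needs an SN2 attack at a ring carbon next to a fully substituted centre, and transannular or C4-opening pathways may compete. The fallback sets out from 20 and comes back at 24, opening at the tertiary carbon with water instead. 20 is desilylated (TBAF/AcOH) to the allylic alcohol F6. F6 is epoxidised on the face of the C5 hydroxyl with VO(acac)2/t-BuOOH (the cis selectivity of medium-ring (Z)-cycloalk-2-enols) to the epimeric epoxy alcohol F7. Acetylation of C5 and C9 (Ac2O, DMAP) gives the epoxy diacetate F8. Dilute HClO4 in THF/H2O at 0 °C opens F8 at the tertiary C4 with inversion to the 3,4-diol F9, which has the target C3 and C4 configurations and one free secondary hydroxyl. Yamaguchi esterification of F9 with angelic acid (2,4,6-trichlorobenzoyl chloride, Et3N, DMAP, toluene) gives 24.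

Step 9 (addition of the labile trans-β-alkoxy alkenyllithium 15 to the hindered ketone). The reagent can eliminate alkoxide, and the ynol ether 12 is heat-sensitive. The fallback sets out from 8 (with 9) and comes back at 16. 9 is alkylated with 2,3-dibromopropene (NaH, THF) to 2-bromo-3-(4-methoxybenzyloxy)prop-1-ene F1. Bromine–lithium exchange (t-BuLi, -78 °C) gives the more robust 2-lithioallyl ether F2, which adds to 8 along the same axial trajectory to give the allyl ether carbinol F3. A cationic iridium hydride catalyst ([Ir(cod)(PMePh2)2]PF6 activated with H2, THF) isomerises the allyl ether of F3 to the (E)-enol ether with OPMB trans to the bulky carbinol carbon, which is 16.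

## Further compounds

F1 | step 9 | 2-bromo-3-(4-methoxybenzyloxy)prop-1-ene | C=C(Br)COCc1ccc(OC)cc1
F2 | step 9 | 3-(4-methoxybenzyloxy)prop-1-en-2-yllithium | [Li]C(=C)COCc1ccc(OC)cc1
F3 | step 9 | allyl ether carbinol: 1-[3-(PMB-oxy)prop-1-en-2-yl] analogue of 16 (same ring configuration) | C=C(C)[C@H]1C[C@@H](O[Si](C)(C)C(C)(C)C)[C@](C)(C=C)[C@](O)(C(=C)COCc2ccc(OC)cc2)[C@H]1Oc3ccc(OC)cc3
F4 | step 10 | 1-O-trimethylsilyl ether of 16 | C=C(C)[C@H]1C[C@@H](O[Si](C)(C)C(C)(C)C)[C@](C)(C=C)[C@](O[Si](C)(C)C)(/C(C)=C/OCc2ccc(OC)cc2)[C@H]1Oc3ccc(OC)cc3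
F5 | step 10 | ring-expanded trimethylsilyl enol ether: (3Z)-1-(PMB-oxy)-8-(PMP-oxy)-5-(TBS-oxy)-9-(trimethylsilyloxy)germacra-3,9,11-triene | C=C(C)[C@H]1C[C@@H](O[Si](C)(C)C(C)(C)C)/C(C)=C\C[C@H](OCc2ccc(OC)cc2)/C(C)=C(\O[Si](C)(C)C)[C@H]1Oc3ccc(OC)cc3
F6 | step 14 | (3Z)-1-(PMB-oxy)-8-(PMP-oxy)germacra-3,11-diene-5,9,10-triol | C=C(C)[C@H]1C[C@@H](O)/C(C)=C\C[C@H](OCc2ccc(OC)cc2)[C@@](C)(O)[C@@H](O)[C@H]1Oc3ccc(OC)cc3
F7 | step 14 | 3,4-epoxide of F6 with the epoxide O cis to the 5-OH (C3 and C4 epimeric to 22) | C=C(C)[C@H]1C[C@@H](O)[C@@]2(C)O[C@H]2C[C@H](OCc3ccc(OC)cc3)[C@@](C)(O)[C@@H](O)[C@H]1Oc4ccc(OC)cc4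
F8 | step 14 | 5,9-diacetate of F7 | C=C(C)[C@H]1C[C@@H](OC(C)=O)[C@@]2(C)O[C@H]2C[C@H](OCc3ccc(OC)cc3)[C@@](C)(O)[C@@H](OC(C)=O)[C@H]1Oc4ccc(OC)cc4
F9 | step 14 | 5,9-diacetoxy-1-(PMB-oxy)-8-(PMP-oxy)germacr-11-ene-3,4,10-triol (C3 and C4 as in target) | C=C(C)[C@H]1C[C@@H](OC(C)=O)[C@](C)(O)[C@@H](O)C[C@H](OCc3ccc(OC)cc3)[C@@](C)(O)[C@@H](OC(C)=O)[C@H]1Oc4ccc(OC)cc4
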